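**Retrosynthetic overview**

- Feature: with the side chain numbered C1' (OCH2) to C7' (CMe2), the target pairs a C5' (S) secondary hydroxyl, erythro, with the trisubstituted C6'(S)–C7' gem-dimethyl oxirane. Direct epoxidation of a 5'-hydroxy-6',7'-ene beside the cis-methyl on C7' would not deliver this pairing reliably.
- Key disconnection: the O–C6' bond of the 6',7'-oxirane, leading back to the Payne isomer 6, a trans-(5'S,6'R)-5',6'-oxirane with a free C7' tertiary hydroxyl.
- Compound 6 comes from the (E)-5'-ene tertiary allylic alcohol 5 by hydroxyl-directed asymmetric epoxidation; 5 comes from geranyl ether 3 by Schenck ene reaction and reduction; 3 comes from phenol 1 and geranyl bromide 2.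
- Ring order: the coumarin bicycle is present in 1; the 5',6'-oxirane is made in step 3; the 6',7'-oxirane closes in step 4 as the 5',6'-oxirane opens.

Key step: step 4

Assumption: the (R,R)-cyclohexanediamine-derived bishydroxamic acid ligand is taken to deliver oxygen to the 5'-Si/6'-Re face of 5; if a calibration run shows the opposite sense, the (S,S)-ligand is used instead and nothing else changes.

**Route**

Step 1
Reactants: 1 7-hydroxy-8-methoxycoumarin; 2 geranyl bromide
Product: 3 7-{[(2E)-3,7-dimethylocta-2,6-dien-1-yl]oxy}-8-methoxycoumarin
Conditions: K2CO3, acetone, reflux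
Reagents that add atoms: none
Why: Williamson ether synthesis, in which the phenoxide of the acidic 7-OH displaces the primary allylic bromide by SN2 at C1', so the 2'E geometry is kept and the lactone is inert to carbonate in acetone.

Step 2
Reactants: 3 7-{[(2E)-3,7-dimethylocta-2,6-dien-1-yl]oxy}-8-methoxycoumarin
Product: 5 7-{[(2E,5E)-7-hydroxy-3,7-dimethylocta-2,5-dien-1-yl]oxy}-8-methoxycoumarin, via tertiary 7'-hydroperoxide 4 (not isolated)
Conditions: O2, TPP (cat.), visible light (>400 nm), CH2Cl2, 0 °C; then PPh3, 0 °C to rt; chromatography
Reagents that add atoms: dioxygen, O=O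
Why: Schenck ene reaction of singlet oxygen at the electron-rich 6',7'-alkene (the 2',3'-alkene is deactivated by the allylic aryloxy group, the coumarin C3=C4 is electron-poor, and visible light avoids coumarin [2+2] chemistry) abstracts a C5' hydrogen to place the hydroperoxide on C7' with a new (E)-5',6'-alkene, and phosphine reduces the O–O bond in the same flask; the regioisomeric secondary 6'-alcohol with an isopropenyl end, expected in comparable amount, should be removed by chromatography.

Step 3
Reactants: 5 7-{[(2E,5E)-7-hydroxy-3,7-dimethylocta-2,5-dien-1-yl]oxy}-8-methoxycoumarin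
Product: 6 7-{[(2E)-4-[(2S,3R)-3-(2-hydroxypropan-2-yl)oxiran-2-yl]-3-methylbut-2-en-1-yl]oxy}-8-methoxycoumarin
Conditions: WO2(acac)2 (5 mol%), (R,R)-bishydroxamic acid ligand (6 mol%), 30% aq H2O2 (2 equiv), NaCl, CH2Cl2, rt
Reagents that add atoms: hydrogen peroxide, OO
Why: Hydroxyl-directed catalytic asymmetric epoxidation of a tertiary allylic alcohol with a tungsten–bishydroxamic acid peroxo catalyst, in which binding of the C7' oxygen to the metal confines oxidation to the adjacent 5',6'-alkene (the 2',3'-alkene and the coumarin are out of reach), concerted oxygen transfer keeps the trans geometry, and the chiral ligand selects the 5'-Si/6'-Re face to set C5' (S) and C6' (R) together.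

Step 4
Reactants: 6 7-{[(2E)-4-[(2S,3R)-3-(2-hydroxypropan-2-yl)oxiran-2-yl]-3-methylbut-2-en-1-yl]oxy}-8-methoxycoumarin
Product: 7 7-{[(2E,5S)-5-[(2S)-3,3-dimethyloxiran-2-yl]-5-hydroxy-3-methylpent-2-en-1-yl]oxy}-8-methoxycoumarin
Conditions: t-BuOK (0.2 equiv), THF (0.02 M), −20 to 0 °C; pH 7 phosphate buffer; Et3N-deactivated silica
Reagents that add atoms: none
Why: Payne rearrangement (base-mediated epoxide migration of a 2,3-epoxy alcohol): the catalytic base deprotonates the C7' hydroxyl and the tertiary alkoxide attacks the neighbouring oxirane carbon C6' from the rear, forming the O–C6' bond of the 6',7'-oxirane while the old C6'–O bond breaks and the C5' oxygen leaves as an alkoxide that takes a proton from the next molecule of 6. The new three-membered ring closes in the 3-exo-tet mode, which is preferred over the four-membered alternative from attack at C5'. C6' is the one new stereocentre and its S configuration follows from stereospecific SN2 inversion of the 6'R centre of the trans-oxirane, whereas C5' keeps its oxygen and its S configuration, so the erythro pair is fixed by the epoxide geometry of step 3 and not by any facial bias. The step needs the equilibrium to lie towards 7, which the gain in oxirane substitution (trisubstituted against disubstituted) and the exchange of a hindered tertiary carbinol for a secondary one should provide, and unchanged 6 can be recovered and resubmitted. It also needs the coumarin lactone and its C3=C4 acceptor to survive, for which the substoichiometric hindered base, high dilution, low temperature and buffered quench are chosen.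

**Compound list**

1 | 7-hydroxy-8-methoxycoumarin | COc1c(O)ccc2ccc(=O)oc12 | starting material
2 | geranyl bromide, (2E)-1-bromo-3,7-dimethylocta-2,6-diene | CC(C)=CCC/C(C)=C/CBr | starting material
3 | 7-{[(2E)-3,7-dimethylocta-2,6-dien-1-yl]oxy}-8-methoxycoumarin | COc1c(OC/C=C(\C)CCC=C(C)C)ccc2ccc(=O)oc12 | intermediate
4 | 7-{[(2E,5E)-7-hydroperoxy-3,7-dimethylocta-2,5-dien-1-yl]oxy}-8-methoxycoumarin | COc1c(OC/C=C(\C)C/C=C/C(C)(C)OO)ccc2ccc(=O)oc12 | intermediate
5 | 7-{[(2E,5E)-7-hydroxy-3,7-dimethylocta-2,5-dien-1-yl]oxy}-8-methoxycoumarin | COc1c(OC/C=C(\C)C/C=C/C(C)(C)O)ccc2ccc(=O)oc12 | intermediate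
6 | 7-{[(2E)-4-[(2S,3R)-3-(2-hydroxypropan-2-yl)oxiran-2-yl]-3-methylbut-2-en-1-yl]oxy}-8-methoxycoumarin | COc1c(OC/C=C(\C)C[C@@H]2O[C@H]2C(C)(C)O)ccc2ccc(=O)oc12 | intermediate
7 | 7-{[(2E,5S)-5-[(2S)-3,3-dimethyloxiran-2-yl]-5-hydroxy-3-methylpent-2-en-1-yl]oxy}-8-methoxycoumarin | COc1c(OC/C=C(\C)C[C@H](O)[C@@H]2OC2(C)C)ccc2ccc(=O)oc12 | target

**Step count and risks**

Total step count: 4. Longest linear sequence: 4 steps.

Steps most likely to fail:

1. Step 4. The epoxide migration may stop at an unfavourable equilibrium, or the alkoxides may open the coumarin lactone before migration is complete. The fallback sets out from 6 and replaces equilibrium control by kinetic trapping. Compound 6 would be treated with NaH (1.1 equiv) and TBSCl (1.2 equiv) in THF at 0 °C, so that the interconverting alkoxides are drained through the much faster silylation of the secondary C5' alkoxide. This should give 7-{[(2E,5S)-5-[(tert-butyldimethylsilyl)oxy]-5-[(2S)-3,3-dimethyloxiran-2-yl]-3-methylpent-2-en-1-yl]oxy}-8-methoxycoumarin F1. Desilylation with TBAF buffered with AcOH in THF at 0 °C, which never generates a free alkoxide, returns to the route at 7.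

2. Step 3. Facial discrimination on this hindered E-disubstituted tertiary allylic alcohol may be poor, or conversion may be slow. The fallback sets out from 5 and replaces catalyst-controlled induction by a racemic directed epoxidation with resolution. VO(acac)2 (cat.) and TBHP in CH2Cl2 at 0 °C to rt should give the trans-epoxide as a racemate with the same chemoselectivity. Preparative chromatography on a chiral stationary phase would then separate 6 from its enantiomer 7-{[(2E)-4-[(2R,3S)-3-(2-hydroxypropan-2-yl)oxiran-2-yl]-3-methylbut-2-en-1-yl]oxy}-8-methoxycoumarin F2. The absolute configuration would be assigned by Mosher analysis of the C5' carbinol after rearrangement, and the route is rejoined at 6.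

3. Step 2. The ene reaction partitions between hydrogen abstraction from C5' and from the C7' methyl, so much material is lost to the regioisomeric secondary hydroperoxide. The fallback sets out from 3 and fixes the regiochemistry by selenium chemistry. Markovnikov hydroxyselenation of the 6',7'-alkene with N-(phenylseleno)phthalimide, water and catalytic CSA in CH2Cl2 should give racemic 7-{[(2E)-7-hydroxy-3,7-dimethyl-6-(phenylselanyl)oct-2-en-1-yl]oxy}-8-methoxycoumarin F3. Oxidation with H2O2 and pyridine in CH2Cl2 at 0 °C to rt gives the selenoxide, whose syn-elimination can only run towards C5' because C7' carries no hydrogen. This delivers the (E)-allylic tertiary alcohol and returns to the route at 5.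

**Further compounds**

F1 | step 4 | 7-{[(2E,5S)-5-[(tert-butyldimethylsilyl)oxy]-5-[(2S)-3,3-dimethyloxiran-2-yl]-3-methylpent-2-en-1-yl]oxy}-8-methoxycoumarin | COc1c(OC/C=C(\C)C[C@H](O[Si](C)(C)C(C)(C)C)[C@@H]2OC2(C)C)ccc2ccc(=O)oc12
F2 | step 3 | 7-{[(2E)-4-[(2R,3S)-3-(2-hydroxypropan-2-yl)oxiran-2-yl]-3-methylbut-2-en-1-yl]oxy}-8-methoxycoumarin | COc1c(OC/C=C(\C)C[C@H]2O[C@@H]2C(C)(C)O)ccc2ccc(=O)oc12
F3 | step 2 | 7-{[(2E)-7-hydroxy-3,7-dimethyl-6-(phenylselanyl)oct-2-en-1-yl]oxy}-8-methoxycoumarin (racemic at C6') | COc1c(OC/C=C(\C)CCC([Se]c3ccccc3)C(C)(C)O)ccc2ccc(=O)oc12
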